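**Retrosynthetic overview** (chain numbered C1 = ester C=O to C15 = ketone CH3; the ring is O–O plus C3–C6)
1. The last bond made is C8–C9, the CH2–C(=O) bond next to quaternary C10. Cutting it gives an eleven-carbon primary iodide (finished 1,2-dioxane ring, methyl ester, C2, C3 and C6 all set) and the nine-carbon chloride of 2,2-dimethyl-6-oxoheptanoic acid. A nickel-catalysed electroreductive cross-electrophile acylation joins them without protecting groups and releases the target itself.
2. Enabling feature: C9 sits between quaternary C10 (no α-H, so no ketene or enolisation, and the new ketone is shielded) and the unbranched C7–C8 spacer. That spacer holds a C8 radical two carbons away from the ring O–O bond, so attack on oxygen would need a four-membered transition state. The O–O bond is itself flanked by quaternary C6 and branched C3.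
3. The 1,2-dioxane ring comes from two stereospecific C–O substitutions, each with inversion: H2O2 opens a temporary oxetane ring (O–C6–C7–C8) at C6, then the hydroperoxide displaces a C3 mesylate (6-exo-tet).
4. C6 comes from Sharpless epoxidation of geraniol (its C1–C6 become C8–C3). C2 and C3 come from a Brown (Z)-crotylboration. The C1 ester comes from the vinyl group by ozonolysis and chlorite oxidation.
5. Ring order: epoxide (step 1), oxetane (step 3, opened in step 7), 1,2-dioxane (step 8). The acyl half comes from aerobic C–C cleavage of 2,2,6-trimethylcyclohexanone.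

Key step: step 14

Remark: the SMILES is read as (2S,3S,6R), with C2-Me/C3-O anti and the C3 side chain cis to the C7 chain on C6. Stereoisomers left by incomplete selectivity in steps 1, 5 and 7 become ring diastereomers at compound 12 and should be removable there by chromatography.

**Step 1**
Reactants: 1 geraniol
Product: 2 (2S,3S)-2,3-epoxygeraniol, [(2S,3S)-3-methyl-3-(4-methylpent-3-en-1-yl)oxiran-2-yl]methanol
Conditions: Ti(OiPr)4 (5 mol %), L-(+)-diethyl tartrate (6 mol %), tBuOOH (decane), 4 Å MS, CH2Cl2, −20 °C
Reagents that add atoms: tert-butyl hydroperoxide, CC(C)(C)OO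
Why: Sharpless asymmetric epoxidation: the catalyst formed from Ti(OiPr)4 and the tartrate binds the allylic hydroxyl, so only the C6=C7 alkene should react, and L-(+)-tartrate should deliver oxygen to the face that gives the (2S,3S)-epoxide, which sets the C6–O stereocentre.

**Step 2**
Reactants: 2 (2S,3S)-2,3-epoxygeraniol
Product: 3 (S)-3,7-dimethyloct-6-ene-1,3-diol
Conditions: NaAlH2(OCH2CH2OMe)2, THF, 0 °C to rt; aq. potassium sodium tartrate
Reagents that add atoms: none
Why: Hydroxyl-directed reductive epoxide opening: the alkoxyaluminate formed at the primary hydroxyl should deliver hydride to the adjacent, less substituted C7, so the 1,3-diol forms and the C6–O bond keeps its configuration.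

**Step 3**
Reactants: 3 (S)-3,7-dimethyloct-6-ene-1,3-diol
Product: 5 (S)-2-methyl-2-(4-methylpent-3-en-1-yl)oxetane, via primary monotosylate 4 (not isolated)
Conditions: KOtBu (1.0 equiv), TsCl (1.0 equiv), THF, 0 °C; then KOtBu (1.2 equiv), 0 to 40 °C
Reagents that add atoms: p-toluenesulfonyl chloride, Cc1ccc(cc1)S(=O)(=O)Cl (its atoms stay in 4 only and leave on ring closure)
Why: Selective sulfonylation of the primary alkoxide followed by Williamson-type 4-exo-tet closure by the tertiary alkoxide should give the oxetane with retention at C6 (no bond to C6 is broken), a temporary ring that masks both hydroxyls and stores the strain used in step 7.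

**Step 4**
Reactants: 5 (S)-2-methyl-2-(4-methylpent-3-en-1-yl)oxetane
Product: 7 3-[(2S)-2-methyloxetan-2-yl]propanal, via secondary ozonide 6 (not isolated)
Conditions: O3, CH2Cl2, −78 °C; then Me2S, −78 °C to rt
Reagents that add atoms: ozone, [O-][O+]=O
Why: Ozonolysis (Criegee mechanism) with reductive work-up should cleave the only alkene to the C3 aldehyde, the oxetane being inert to ozone and to Me2S.

**Step 5**
Reactants: 7 3-[(2S)-2-methyloxetan-2-yl]propanal
Product: 9 (3R,4R)-3-methyl-6-[(2S)-2-methyloxetan-2-yl]hex-1-en-4-ol, via borinate ester 8 (not isolated)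
Conditions: (Z)-2-butene, n-BuLi, KOtBu, THF, −78 to −45 °C; (−)-Ipc2BOMe, −78 °C; BF3·OEt2, −78 °C; then 7, −78 °C; then NaOH, H2O2, 0 °C to rt
Reagents that add atoms: (Z)-2-butene, C/C=C\C; (−)-B-methoxydiisopinocampheylborane, COB([C@@H]1C[C@@H]2C[C@H]([C@H]1C)C2(C)C)[C@@H]1C[C@@H]2C[C@H]([C@H]1C)C2(C)C (boron and Ipc groups stay in 8 only)
Why: Brown asymmetric crotylboration: the closed chair (Zimmerman–Traxler) transition state should translate the Z geometry into the 2,3-syn relationship, and the isopinocampheyl groups derived from (+)-α-pinene should direct attack to the Si face of the aldehyde, which sets C2 and C3 as (3R,4R) independently of remote C6 while the THF solvent buffers BF3 against the oxetane.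

**Step 6**
Reactants: 9 (3R,4R)-3-methyl-6-[(2S)-2-methyloxetan-2-yl]hex-1-en-4-ol
Product: 10 (3R,4R)-3-methyl-6-[(2S)-2-methyloxetan-2-yl]hex-1-en-4-yl methanesulfonate
Conditions: MsCl, Et3N, CH2Cl2, 0 °C
Reagents that add atoms: methanesulfonyl chloride, CS(=O)(=O)Cl
Why: Standard mesylation of the secondary alcohol with retention at C3, under basic conditions that should leave oxetane and alkene untouched.

**Step 7**
Reactants: 10 the oxetane mesylate
Product: 11 (3R,4R,7R)-7-hydroperoxy-9-hydroxy-3,7-dimethylnon-1-en-4-yl methanesulfonate
Conditions: anhydrous H2O2 in Et2O (10 equiv), TMSOTf (15 mol %), Et2O, −40 to 0 °C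
Reagents that add atoms: hydrogen peroxide, OO
Why: Lewis acid catalysed perhydrolysis of a 2,2-disubstituted oxetane: strain release and the developing positive charge at the tertiary carbon should steer H2O2 to C6 with backside attack, so the C6–O bond is replaced with inversion to give the (R)-hydroperoxide and the C8 hydroxyl is freed in the same event.

**Step 8**
Reactants: 11 the hydroperoxy mesylate
Product: 12 2-[(3R,6S)-6-[(2R)-but-3-en-2-yl]-3-methyl-1,2-dioxan-3-yl]ethan-1-ol
Conditions: KOtBu (1.05 equiv), 18-crown-6, THF (dilute), 0 °C
Reagents that add atoms: none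
Why: Intramolecular alkylation of a hydroperoxide: the much more acidic OOH is deprotonated selectively and the peroxy anion should displace the C3 mesylate in a 6-exo-tet SN2 closure with inversion, which turns the syn mesylate into the 2,3-anti (3S) arrangement and places the C3 and C6 carbon chains cis on the new 1,2-dioxane ring.

**Step 9**
Reactants: 12 the dioxane alkenol
Product: 14 (2S)-2-[(3S,6R)-6-(2-hydroxyethyl)-6-methyl-1,2-dioxan-3-yl]propanoic acid, via aldehyde 13 (not isolated)
Conditions: O3, MeCN/H2O (9:1), 0 °C; then NaClO2, NaH2PO4, 0 °C to rt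
Reagents that add atoms: ozone, [O-][O+]=O; water, O; sodium chlorite, [Na+].[O-]Cl=O
Why: Ozonolysis in aqueous acetonitrile (water traps the carbonyl oxide, so the aldehyde forms directly) telescoped with a Pinnick-type chlorite oxidation (the H2O2 formed scavenges HOCl) should shorten the vinyl group to the C1 acid without isolating the epimerisable, elimination-prone β-peroxy aldehyde and without touching the O–O bond or the primary alcohol.

**Step 10**
Reactants: 14 the hydroxy acid
Product: 15 methyl (2S)-2-[(3S,6R)-6-(2-hydroxyethyl)-6-methyl-1,2-dioxan-3-yl]propanoate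
Conditions: TMSCHN2 (hexanes), toluene/MeOH, 0 °C
Reagents that add atoms: trimethylsilyldiazomethane, C[Si](C)(C)C=[N+]=[N-]
Why: Methyl esterification with trimethylsilyldiazomethane starts with protonation of the diazo carbon by the acid, so it is base-free and should spare the C2 stereocentre, the primary alcohol and the retro-oxa-Michael-prone C3–O bond.

**Step 11**
Reactants: 15 the hydroxy ester
Product: 16 methyl (2S)-2-[(3S,6R)-6-(2-iodoethyl)-6-methyl-1,2-dioxan-3-yl]propanoate
Conditions: PPh3, I2, imidazole premixed in CH2Cl2, 0 °C; then 15, 0 °C, dark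
Reagents that add atoms: iodine, II
Why: Appel-type (Garegg–Samuelsson) iodination: the phosphine is consumed as the iodophosphonium salt before the substrate is added, so SN2 displacement at primary C8 should outrun deoxygenation of the hindered dialkyl peroxide.

**Step 12**
Reactants: 17 2,2,6-trimethylcyclohexanone (racemic)
Product: 19 2,2-dimethyl-6-oxoheptanoic acid (geronic acid), via hydroperoxy ketone 18 (not isolated)
Conditions: Cu(NO3)2·3H2O (5 mol %), O2 (1 atm), AcOH/H2O, 70 °C
Reagents that add atoms: dioxygen, O=O
Why: Copper-catalysed aerobic α-oxygenation and C–C cleavage of an α-branched ketone: 17 can enolise only towards its CHMe carbon, so O2 is taken up there and the tertiary α-hydroperoxy ketone should collapse to the keto acid with all nine carbons kept and the racemic stereocentre erased.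

**Step 13**
Reactants: 19 2,2-dimethyl-6-oxoheptanoic acid
Product: 20 2,2-dimethyl-6-oxoheptanoyl chloride
Conditions: (COCl)2, DMF (cat.), CH2Cl2, 0 °C to rt
Reagents that add atoms: oxalyl chloride, O=C(Cl)C(=O)Cl
Why: Vilsmeier-catalysed acid chloride formation, which should be clean because the acid has no α-hydrogen (no ketene) and the remote methyl ketone is inert.

**Step 14**
Reactants: 16 the dioxane iodide; 20 2,2-dimethyl-6-oxoheptanoyl chloride (1.5 equiv)
Product: 21 diacarperoxide B
Conditions: NiBr2(dme) (10 mol %), 4,4'-di-tert-butyl-2,2'-bipyridine (12 mol %), nBu4NBF4 (0.1 M), N,N-dimethylacetamide, undivided cell, reticulated vitreous carbon cathode, Zn anode, cathode held at the nickel wave (ca. −1.3 V vs SCE), 0 °C to rt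
Reagents that add atoms: none
Why: Cathodic reduction of the divalent nickel precatalyst gives zerovalent nickel, which inserts into the C9–Cl bond of 20; a monovalent nickel species abstracts iodine from 16, the primary C8 radical is trapped by the acylnickel complex, and reductive elimination from the trivalent acyl(alkyl)nickel forges C8–C9 while the zinc anode is oxidised in the counter-reaction. The closest known reaction type is the nickel/bipyridine-catalysed reductive cross-electrophile coupling of primary alkyl iodides with acid chlorides, which is established with metal powders and with a cathode plus sacrificial anode and accepts pivaloyl-type acyl partners. No ring is closed and no stereocentre is made: C2, C3 and C6 are spectators, and the neutral, base-free medium should leave the C2–H and the β-peroxy ester unit untouched. Cross- over homo-coupling is secured by the different activation modes of the partners (two-electron insertion into C(sp2)–Cl, halogen-atom abstraction from C(sp3)–I) and by the excess of 20. The critical chemoselectivity is C–I and C–Cl over O–O: electron transfer to a dialkyl peroxide is dissociative, has a high intrinsic barrier and should need a potential well beyond the nickel wave, which is why a potentiostat replaces a metal powder; the O–O bond is also shielded by quaternary C6 and branched C3, and the C8 radical, held off by C7 and C6, could reach oxygen only through a strained four-membered transition state. Quaternary C10 rules out ketene formation and enolisation and shields the new C9 ketone from further reduction, the C14 ketone and C1 ester are inert to acylnickel chemistry, and so this single operation adds nine carbons, both ketones and the quaternary centre and releases 21 directly.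

**Compound list**
1 | geraniol | CC(C)=CCC/C(C)=C/CO | starting material
2 | (2S,3S)-2,3-epoxygeraniol | CC(C)=CCC[C@]1(C)O[C@H]1CO | intermediate
3 | (S)-3,7-dimethyloct-6-ene-1,3-diol | CC(C)=CCC[C@](C)(O)CCO | intermediate
4 | (S)-3-hydroxy-3,7-dimethyloct-6-en-1-yl 4-methylbenzenesulfonate | CC(C)=CCC[C@](C)(O)CCOS(=O)(=O)c1ccc(C)cc1 | intermediate (not isolated)
5 | (S)-2-methyl-2-(4-methylpent-3-en-1-yl)oxetane | CC(C)=CCC[C@@]1(C)CCO1 | intermediate
6 | 3,3-dimethyl-5-{2-[(2S)-2-methyloxetan-2-yl]ethyl}-1,2,4-trioxolane (epimers at the acetal carbon) | CC1(C)OOC(CC[C@@]2(C)CCO2)O1 | intermediate (not isolated)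
7 | 3-[(2S)-2-methyloxetan-2-yl]propanal | O=CCC[C@@]1(C)CCO1 | intermediate
8 | diisopinocampheylborinate ester of 9 | C=C[C@@H](C)[C@H](OB([C@@H]1C[C@@H]2C[C@H]([C@H]1C)C2(C)C)[C@@H]1C[C@@H]2C[C@H]([C@H]1C)C2(C)C)CC[C@@]1(C)CCO1 | intermediate (not isolated)
9 | (3R,4R)-3-methyl-6-[(2S)-2-methyloxetan-2-yl]hex-1-en-4-ol | C=C[C@@H](C)[C@H](O)CC[C@@]1(C)CCO1 | intermediate
10 | (3R,4R)-3-methyl-6-[(2S)-2-methyloxetan-2-yl]hex-1-en-4-yl methanesulfonate | C=C[C@@H](C)[C@H](OS(C)(=O)=O)CC[C@@]1(C)CCO1 | intermediate
11 | (3R,4R,7R)-7-hydroperoxy-9-hydroxy-3,7-dimethylnon-1-en-4-yl methanesulfonate | C=C[C@@H](C)[C@H](OS(C)(=O)=O)CC[C@](C)(CCO)OO | intermediate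
12 | 2-[(3R,6S)-6-[(2R)-but-3-en-2-yl]-3-methyl-1,2-dioxan-3-yl]ethan-1-ol | C=C[C@@H](C)[C@@H]1CC[C@](C)(CCO)OO1 | intermediate
13 | (2S)-2-[(3S,6R)-6-(2-hydroxyethyl)-6-methyl-1,2-dioxan-3-yl]propanal | O=C[C@@H](C)[C@@H]1CC[C@](C)(CCO)OO1 | intermediate (not isolated)
14 | (2S)-2-[(3S,6R)-6-(2-hydroxyethyl)-6-methyl-1,2-dioxan-3-yl]propanoic acid | OC(=O)[C@@H](C)[C@@H]1CC[C@](C)(CCO)OO1 | intermediate
15 | methyl (2S)-2-[(3S,6R)-6-(2-hydroxyethyl)-6-methyl-1,2-dioxan-3-yl]propanoate | COC(=O)[C@@H](C)[C@@H]1CC[C@](C)(CCO)OO1 | intermediate
16 | methyl (2S)-2-[(3S,6R)-6-(2-iodoethyl)-6-methyl-1,2-dioxan-3-yl]propanoate | COC(=O)[C@@H](C)[C@@H]1CC[C@](C)(CCI)OO1 | intermediate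
17 | 2,2,6-trimethylcyclohexanone (racemic) | CC1CCCC(C)(C)C1=O | starting material
18 | 2-hydroperoxy-2,6,6-trimethylcyclohexan-1-one (racemic) | CC1(OO)CCCC(C)(C)C1=O | intermediate (not isolated)
19 | 2,2-dimethyl-6-oxoheptanoic acid | CC(=O)CCCC(C)(C)C(=O)O | intermediate
20 | 2,2-dimethyl-6-oxoheptanoyl chloride | CC(=O)CCCC(C)(C)C(=O)Cl | intermediate
21 | diacarperoxide B, methyl (2S)-2-[(3S,6R)-6-(4,4-dimethyl-3,8-dioxononyl)-6-methyl-1,2-dioxan-3-yl]propanoate | COC(=O)[C@@H](C)[C@@H]1CC[C@](C)(CCC(=O)C(C)(C)CCCC(C)=O)OO1 | target

**Step count**
Total step count: 14.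
Longest linear sequence: 12 (steps 1–11, then 14).

**Steps most likely to fail**

1. **Step 14.** What may go wrong:
   - inner-sphere cleavage of the O–O bond by low-valent nickel
   - decarbonylation of the hindered acylnickel
   - dimerisation or hydrodehalogenation at C8

   Fallback, from 16 (with 20) back to 21: move to a two-electron transmetalation manifold with no free C8 radical and no nickel. Zinc insertion into the C–I bond (Zn dust, LiCl, THF, rt) should give the alkylzinc iodide F1. This is acylated with 20 under zerovalent palladium catalysis (Pd(PPh3)4, THF, 0 °C to rt, Negishi acylation). Organozinc reagents and zerovalent palladium couplings are a manifold in which cyclic dialkyl peroxides are expected to persist.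

2. **Step 7.** What may go wrong:
   - ionisation at C6 ahead of nucleophilic attack, with loss of stereochemical fidelity or elimination
   - attack of the product hydroperoxide on unreacted oxetane

   Fallback, from 10 back to 12: reverse the order of the two C–O bond formations so that the oxetane opening becomes intramolecular. Displacement of the C3 mesylate with H2O2/KOH (MeOH, 0 °C to rt, SN2 with inversion) should give the secondary hydroperoxide oxetane F2. Catalytic TMSOTf (CH2Cl2, −20 °C) should then trigger a 6-exo hydroperoxide–oxetane cyclisation at C6 with inversion. This delivers 12 directly and bypasses 11.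

3. **Step 8.** What may go wrong: E2 elimination or sluggish substitution at the β-branched secondary mesylate.

   Fallback, from 7 back to 15: close the ring by conjugate addition instead of substitution.
   - Wittig olefination of 7 with methyl 2-(triphenylphosphoranylidene)propanoate (toluene, 40 °C) should give the (E)-enoate oxetane F3.
   - Perhydrolysis as in step 7 should give the hydroperoxy enoate F4.
   - Et2NH in CF3CH2OH should promote 6-exo-trig oxa-Michael closure to 15.

   C6 stays defined, but C2 and C3 are then under substrate control only, so the diastereomers would have to be separated by chromatography.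

**Further compounds**
F1 | step 14 | {2-[(3R,6S)-6-[(2S)-1-methoxy-1-oxopropan-2-yl]-3-methyl-1,2-dioxan-3-yl]ethyl}zinc iodide | COC(=O)[C@@H](C)[C@@H]1CC[C@](C)(CC[Zn]I)OO1
F2 | step 7 | (2S)-2-[(3S,4R)-3-hydroperoxy-4-methylhex-5-en-1-yl]-2-methyloxetane | C=C[C@@H](C)[C@@H](OO)CC[C@@]1(C)CCO1
F3 | step 8 | methyl (E)-2-methyl-5-[(2S)-2-methyloxetan-2-yl]pent-2-enoate | COC(=O)/C(C)=C/CC[C@@]1(C)CCO1
F4 | step 8 | methyl (R,E)-6-hydroperoxy-8-hydroxy-2,6-dimethyloct-2-enoate | COC(=O)/C(C)=C/CC[C@](C)(CCO)OO
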